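**Plan**
1. Retrosynthesis: open the lactone (C1–O), take the C15=C16 alkene back to an alkyne and cut C16–C17 (acetylide plus a six-membered chloro lactone), cut C2=C3 and N–C22 of the tetrahydropyridine ring, then cut C5–C6 and C8–C9 of the piperidine ring together.
2. Enabling feature: N is flanked by C5 and the spiro carbon C9, both of which can become N-acyliminium carbons, and the C6–C7–C8 bridge of the piperidine ring is one allyl unit (allylsilane nucleophile at C8, then alkene nucleophile at C6). The C13–C14–C15 arm, cis to N on the cyclopentane ring, closes a temporary γ-lactam (N–C15) that supplies the acyl group and locks C9, C13 and C14.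
3. Forward order: cyclopentanone → cis-fused bicyclic lactam → piperidine ring by a (3+3) annulation → lactam opened and tetrahydropyridine ring closed → side chain by acetylide addition → 15-membered lactone → Z-alkene.
4. Stereochemistry: C14 from methyl (R)-lactate (SN2 inversion); C13 by equilibration in the bicyclic lactam; C9 by the obligatory cis ring fusion in the annulation; C5 by hydride addition to the cyclic ketimine; C17 by CBS reduction; chloroalkene geometry from the lactone ring; C15=C16 by Lindlar reduction.

Key step: step 7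

Remark on the chemistry: locants follow the chain C1 (lactone C=O), C2=C3, C4, C5 (N–CH), C6–C8, C9 (spiro C), C10–C12, C13, C14 (CH–CH3), C15=C16, C17 (CH–OH), C18=C19(Cl), C20, C21 (O–CH2), C22 (N–CH2); compounds 1, 3, 9, 13, 21 and 26 are assumed to be purchasable.

Step 1
Reactants: 1 methyl (R)-lactate
Product: 2 methyl (2R)-2-(trifluoromethylsulfonyloxy)propanoate
Conditions: Tf2O, 2,6-lutidine, CH2Cl2, −78 to 0 °C
Reagents that add atoms: trifluoromethanesulfonic anhydride, O=S(=O)(OS(=O)(=O)C(F)(F)F)C(F)(F)F
Why: O-sulfonylation leaves the C–O bond intact (retention) and gives an α-carbonyl triflate that reacts by clean SN2 substitution in step 2.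

Step 2
Reactants: 3 tert-butyl 2-oxocyclopentane-1-carboxylate; 2 methyl (2R)-2-(trifluoromethylsulfonyloxy)propanoate
Product: 4 tert-butyl 1-[(2R)-1-methoxy-1-oxopropan-2-yl]-2-oxocyclopentane-1-carboxylate
Conditions: NaH, THF, 0 °C; then 2, −20 °C to rt
Reagents that add atoms: none
Why: SN2 C-alkylation of the stabilised β-keto ester enolate by the α-triflyloxy ester proceeds with inversion and fixes the future C14 as 2R; the new quaternary ring carbon forms as a mixture that disappears in step 3.

Step 3
Reactants: 4 tert-butyl 1-[(2R)-1-methoxy-1-oxopropan-2-yl]-2-oxocyclopentane-1-carboxylate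
Product: 6 methyl (2R)-2-(2-oxocyclopentyl)propanoate, via β-keto acid 5 (not isolated)
Conditions: CF3CO2H, CH2Cl2, rt; then toluene, 80 °C
Reagents that add atoms: none
Why: Acidolysis of the tert-butyl ester and thermal decarboxylation of the β-keto acid leave the methyl ester and the C14 centre (not α to the ketone) untouched, while the ring α-carbon (C13) stays epimerisable on purpose.

Step 4
Reactants: 6 methyl (2R)-2-(2-oxocyclopentyl)propanoate
Product: 8 (3R,3aR,6aS)-6a-methoxy-3-methylhexahydrocyclopenta[b]pyrrol-2(1H)-one, via hydroxy lactam 7 (not isolated)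
Conditions: NH3 (7 M in MeOH), 50 °C, sealed tube; then MeOH, PPTS (cat.), rt
Reagents that add atoms: ammonia, N; methanol, CO
Why: Ammonolysis and ring closure of the γ-keto ester give the ring–chain tautomeric hydroxy lactam, in which C13 equilibrates through the open keto amide to the cis-fused isomer with the C14 methyl on the convex face, and acid-catalysed N,O-acetal exchange with methanol then gives the stable methoxy lactam.

Step 5
Reactants: 9 3,3-diethoxypropan-1-ol
Product: 10 3,3-diethoxypropyl 2,2-dimethylpropanoate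
Conditions: t-BuCOCl, pyridine, DMAP (cat.), CH2Cl2, 0 °C to rt
Reagents that add atoms: pivaloyl chloride, CC(C)(C)C(=O)Cl
Why: Routine O-acylation; the pivalate tolerates NaH and TiCl4 and is removed reductively in step 9.

Step 6
Reactants: 8 (3R,3aR,6aS)-6a-methoxy-3-methylhexahydrocyclopenta[b]pyrrol-2(1H)-one; 10 3,3-diethoxypropyl 2,2-dimethylpropanoate
Product: 12 3-ethoxy-3-[(3R,3aR,6aS)-6a-methoxy-3-methyl-2-oxohexahydrocyclopenta[b]pyrrol-1(2H)-yl]propyl 2,2-dimethylpropanoate, via α-chloro ether 11 (not isolated)
Conditions: 10, AcCl, ZnBr2 (cat.), CH2Cl2, rt; added to 8, NaH, THF, 0 °C to rt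
Reagents that add atoms: none
Why: Acetal–acid chloride exchange gives the α-chloro ether, which N-alkylates the lactam sodium salt through its oxocarbenium character (the reaction type of N-alkoxymethylation of lactams) and installs the second N,O-acetal carbon (C5) as an inconsequential epimer mixture.

Step 7
Reactants: 12 3-ethoxy-3-[(3R,3aR,6aS)-6a-methoxy-3-methyl-2-oxohexahydrocyclopenta[b]pyrrol-1(2H)-yl]propyl 2,2-dimethylpropanoate; 13 allyltrimethylsilane
Product: 15 tricyclic 7-chloro γ-lactam (piperidine ring N–C5–C6–C7–C8–C9 closed; 2-(pivaloyloxy)ethyl at C5), via C9-allyl lactam 14 (not isolated)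
Conditions: 13 (1.05 equiv), TiCl4 (2.2 equiv), CH2Cl2, −78 to 0 °C
Reagents that add atoms: titanium tetrachloride, Cl[Ti](Cl)(Cl)Cl
Why: TiCl4 ionises the tertiary C9 N,O-acetal to a bicyclic N-acyliminium ion, which allyltrimethylsilane attacks in the Hosomi–Sakurai (SE2′) sense to form C8–C9 (14); the second N,O-acetal then ionises and the new terminal alkene attacks the C5 N-acyliminium ion (aza-Prins cyclisation) to form C5–C6, the secondary C7 cation being captured by chloride. The closest known reaction types are the allylation of ring-fused α-alkoxy lactams and the aza-Prins cyclisation of N-acyl homoallylamines to 4-chloropiperidines; with one equivalent of silane the reverse order (allylation at C5, then cyclisation onto C9) leads to the same product. The piperidine ring closes in the 6-endo-trig mode through a chair-like transition state. C9 is controlled by the temporary γ-lactam: the five–five ring fusion can only be cis, so C8 enters on the convex face, syn to H13, and C13/C14 are safe because no base is present. C5 is not controlled reliably (A(1,3) strain to the lactam carbonyl opposes a 1,3-diaxial contact with the axial C10 methylene), so both epimers are carried on and C5 is set in step 10; the C7 chloride is removed in step 8. The step needs exactly one allyl group per molecule and capture of the cation before elimination, which the silane stoichiometry and the chloride-rich TiCl4 medium secure.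

Step 8
Reactants: 15 tricyclic 7-chloro γ-lactam
Product: 16 tricyclic γ-lactam (C7 now CH2)
Conditions: Bu3SnH, AIBN (cat.), toluene, 100 °C
Reagents that add atoms: none
Why: Radical chain dehalogenation replaces the secondary C–Cl bond by C–H and erases the C7 stereocentre; lactam and pivalate are inert.

Step 9
Reactants: 16 tricyclic γ-lactam
Product: 17 (2R)-2-[(1R,5S)-7-(2-hydroxyethyl)-6-azaspiro[4.5]decan-1-yl]propan-1-ol (both C5 epimers)
Conditions: LiNH2BH3 (from BH3·NH3 and LiN(iPr)2), THF, 0 to 40 °C; then aq. HCl; NaOH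
Reagents that add atoms: none
Why: Lithium amidotrihydroborate reduces tertiary amides with C–N cleavage to primary alcohols (collapse of the hemiaminal to the aldehyde, then reduction), which frees the hindered piperidine N–H and the C15 carbinol and removes the pivalate in the same flask; no stereocentre is touched.

Step 10
Reactants: 17 (2R)-2-[(1R,5S)-7-(2-hydroxyethyl)-6-azaspiro[4.5]decan-1-yl]propan-1-ol (both C5 epimers)
Product: 20 (2R)-2-[(1R,5S,7R)-7-(2-hydroxyethyl)-6-azaspiro[4.5]decan-1-yl]propan-1-ol, via N-chloroamine 18 (not isolated), via cyclic ketimine 19 (not isolated)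
Conditions: N-chlorosuccinimide, CH2Cl2, 0 °C; DBU, 40 °C; then NaBH4, MeOH, −40 °C
Reagents that add atoms: none
Why: N-chlorination and dehydrochlorination can only give the C5=N ketimine because C9 is quaternary, and borohydride reduction of this half-chair imine adds hydride anti to the C13 side chain so that C4 ends equatorial and cis to C13 (5R), the outcome established for closely related 6-azaspiro[4.5]dec-6-enes.

Step 11
Reactants: 20 (2R)-2-[(1R,5S,7R)-7-(2-hydroxyethyl)-6-azaspiro[4.5]decan-1-yl]propan-1-ol; 21 methyl 2-(dimethoxyphosphoryl)prop-2-enoate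
Product: 22 methyl 2-(dimethoxyphosphoryl)-3-[(1R,5S,7R)-7-(2-hydroxyethyl)-1-[(2R)-1-hydroxypropan-2-yl]-6-azaspiro[4.5]decan-6-yl]propanoate
Conditions: 21, MeOH, 40 °C
Reagents that add atoms: none
Why: Aza-Michael addition of the secondary amine to the doubly activated terminal alkene forms N–C22; the hydroxyl groups do not compete and the new centre α to phosphorus is lost in step 12.

Step 12
Reactants: 22 methyl 2-(dimethoxyphosphoryl)-3-[(1R,5S,7R)-7-(2-hydroxyethyl)-1-[(2R)-1-hydroxypropan-2-yl]-6-azaspiro[4.5]decan-6-yl]propanoate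
Product: 24 tricyclic enoate aldehyde (methyl ester at C1; C2=C3; CHO at C15), via dialdehyde 23 (not isolated)
Conditions: (COCl)2, DMSO, CH2Cl2, −78 °C; Et3N, to 0 °C; then LiCl, DBU, MeCN, 0 °C
Reagents that add atoms: none
Why: Swern oxidation of both primary alcohols is followed by an intramolecular Horner–Wadsworth–Emmons olefination in which the phosphonate carbanion reaches the C3 aldehyde through a six-membered ring far faster than the C15 aldehyde through a seven-membered ring, closing the tetrahydropyridine ring with the C2=C3 enoate under conditions that spare the α-methyl aldehyde.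

Step 13
Reactants: 24 tricyclic enoate aldehyde
Product: 25 tricyclic enoate alkyne (C15≡C16–H)
Conditions: dimethyl (1-diazo-2-oxopropyl)phosphonate, K2CO3, MeOH, 0 °C to rt
Reagents that add atoms: dimethyl (1-diazo-2-oxopropyl)phosphonate, CC(=O)C(=[N+]=[N-])P(=O)(OC)OC
Why: Ohira–Bestmann (Seyferth–Gilbert) homologation turns the aldehyde into the terminal alkyne, adding C16, under K2CO3/MeOH that the α-stereocentre tolerates at low temperature.

Step 14
Reactants: 26 dihydro-2H-pyran-2,4(3H)-dione
Product: 27 4-chloro-5,6-dihydro-2H-pyran-2-one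
Conditions: (COCl)2, DMF (cat.), CH2Cl2, 0 °C to rt
Reagents that add atoms: oxalyl chloride, O=C(Cl)C(=O)Cl
Why: Vilsmeier-type chlorination of the enol of the β-keto lactone (a vinylogous acid) gives the β-chloro enoate; the six-membered ring fixes the carbonyl carbon and the ring CH2 cis on the alkene, which is the C17/C20 relationship of the target.

Step 15
Reactants: 25 tricyclic enoate alkyne; 27 4-chloro-5,6-dihydro-2H-pyran-2-one
Product: 28 hydroxy ynone (C15≡C16–C17(=O)–C18H=C19(Cl)–C20H2–C21H2–OH; C17 and C20 cis)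
Conditions: LiN(SiMe3)2, THF, −78 °C; then 27, −78 °C; aq. NH4Cl
Reagents that add atoms: none
Why: Acylation of the lithium acetylide by the lactone (1,2-addition; the tetrahedral lactolate prevents a second addition and opens on work-up) forms C16–C17 and passes the alkene geometry of the ring on to C18=C19.

Step 16
Reactants: 28 hydroxy ynone
Product: 29 propargylic alcohol diol (17S by CIP at the alkyne stage; same spatial arrangement as 17R in the target)
Conditions: (S)-1-methyl-3,3-diphenyltetrahydro-1H,3H-pyrrolo[1,2-c][1,3,2]oxazaborole ((S)-Me-CBS), catecholborane, toluene/CH2Cl2, −78 °C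
Reagents that add atoms: none
Why: Corey–Bakshi–Shibata reduction, in which the rod-like alkynyl group acts as the small and the chloroalkenyl group as the large substituent, so that the (S)-catalyst sets the C17 carbinol as in the target.

Step 17
Reactants: 29 propargylic alcohol diol
Product: 30 seco acid (C1 carboxylic acid; free C17 and C21 hydroxyls)
Conditions: LiOH, THF/H2O, rt; then aq. HCl to pH 7
Reagents that add atoms: lithium hydroxide, [Li+].[OH-]
Why: Saponification of the methyl enoate; alkyne, vinyl chloride and the free alcohols are stable to aqueous LiOH.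

Step 18
Reactants: 30 seco acid
Product: 32 15,16-didehydro macrolactone (ring alkyne), via mixed anhydride 31 (not isolated)
Conditions: 2,4,6-trichlorobenzoyl chloride, Et3N, THF, rt; then DMAP, toluene, 80 °C, high dilution
Reagents that add atoms: none
Why: Yamaguchi macrolactonisation under high dilution; the primary C21 hydroxyl closes the 15-membered ring, whereas the secondary C17 hydroxyl would have to close an 11-membered ring that contains the alkyne.

Step 19
Reactants: 32 15,16-didehydro macrolactone
Product: 33 target (5R,9S,13R,14S,17R; 15Z; 18E)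
Conditions: H2 (1 atm), Pd/CaCO3 poisoned with Pb(OAc)2, quinoline, EtOAc, rt
Reagents that add atoms: none
Why: Lindlar semi-hydrogenation adds H2 syn to the ring alkyne and gives the Z C15=C16 alkene; the trisubstituted vinyl chloride and the enoate are not reduced on the poisoned catalyst.

**Compound list**
1 | methyl (R)-lactate (methyl (2R)-2-hydroxypropanoate) | C[C@@H](O)C(=O)OC | starting material
2 | methyl (2R)-2-(trifluoromethylsulfonyloxy)propanoate | C[C@@H](OS(=O)(=O)C(F)(F)F)C(=O)OC | intermediate
3 | tert-butyl 2-oxocyclopentane-1-carboxylate (racemic) | O=C1CCCC1C(=O)OC(C)(C)C | starting material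
4 | tert-butyl 1-[(2R)-1-methoxy-1-oxopropan-2-yl]-2-oxocyclopentane-1-carboxylate (both ring epimers) | C[C@H](C1(C(=O)OC(C)(C)C)CCCC1=O)C(=O)OC | intermediate
5 | 1-[(2R)-1-methoxy-1-oxopropan-2-yl]-2-oxocyclopentane-1-carboxylic acid (β-keto acid, not isolated) | C[C@H](C1(C(=O)O)CCCC1=O)C(=O)OC | intermediate
6 | methyl (2R)-2-(2-oxocyclopentyl)propanoate (epimers at the ring carbon) | C[C@H](C1CCCC1=O)C(=O)OC | intermediate
7 | (3R)-6a-hydroxy-3-methylhexahydrocyclopenta[b]pyrrol-2(1H)-one (hydroxy lactam, not isolated) | C[C@@H]1C2CCCC2(O)NC1=O | intermediate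
8 | (3R,3aR,6aS)-6a-methoxy-3-methylhexahydrocyclopenta[b]pyrrol-2(1H)-one (cis-fused; CH3, H-3a and OCH3 on one face) | C[C@@H]1[C@H]2CCC[C@@]2(OC)NC1=O | intermediate
9 | 3,3-diethoxypropan-1-ol | CCOC(CCO)OCC | starting material
10 | 3,3-diethoxypropyl 2,2-dimethylpropanoate | CCOC(CCOC(=O)C(C)(C)C)OCC | intermediate
11 | 3-chloro-3-ethoxypropyl 2,2-dimethylpropanoate (α-chloro ether, not isolated) | CCOC(Cl)CCOC(=O)C(C)(C)C | intermediate
12 | 3-ethoxy-3-[(3R,3aR,6aS)-6a-methoxy-3-methyl-2-oxohexahydrocyclopenta[b]pyrrol-1(2H)-yl]propyl 2,2-dimethylpropanoate (both epimers at the N,O-acetal carbon) | C[C@@H]1[C@H]2CCC[C@@]2(OC)N(C(CCOC(=O)C(C)(C)C)OCC)C1=O | intermediate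
13 | allyltrimethylsilane | C=CC[Si](C)(C)C | starting material
14 | 3-[(3R,3aR,6aS)-6a-allyl-3-methyl-2-oxohexahydrocyclopenta[b]pyrrol-1(2H)-yl]-3-ethoxypropyl 2,2-dimethylpropanoate (not isolated) | C[C@@H]1[C@H]2CCC[C@@]2(CC=C)N(C(CCOC(=O)C(C)(C)C)OCC)C1=O | intermediate
15 | tricyclic 7-chloro γ-lactam: N–C15(=O)–C14(CH3)–C13 lactam fused to the cyclopentane and to the new piperidine ring; Cl at C7; CH2CH2OPiv at C5; 9S,13R,14R; C5 and C7 as mixtures | C[C@@H]1[C@H]2CCC[C@]23CC(Cl)CC(CCOC(=O)C(C)(C)C)N3C1=O | intermediate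
16 | tricyclic γ-lactam as 15 with CH2 at C7 (9S,13R,14R; both C5 epimers) | C[C@@H]1[C@H]2CCC[C@]23CCCC(CCOC(=O)C(C)(C)C)N3C1=O | intermediate
17 | (2R)-2-[(1R,5S)-7-(2-hydroxyethyl)-6-azaspiro[4.5]decan-1-yl]propan-1-ol (both epimers at spiro-ring C7 = C5) | C[C@@H](CO)[C@H]1CCC[C@]12CCCC(CCO)N2 | intermediate
18 | N-chloro derivative of 17 (not isolated) | C[C@@H](CO)[C@H]1CCC[C@]12CCCC(CCO)N2Cl | intermediate
19 | (2R)-2-[(1R,5S)-7-(2-hydroxyethyl)-6-azaspiro[4.5]dec-6-en-1-yl]propan-1-ol (cyclic ketimine, not isolated) | C[C@@H](CO)[C@H]1CCC[C@]12CCCC(CCO)=N2 | intermediate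
20 | (2R)-2-[(1R,5S,7R)-7-(2-hydroxyethyl)-6-azaspiro[4.5]decan-1-yl]propan-1-ol | C[C@@H](CO)[C@H]1CCC[C@]12CCC[C@H](CCO)N2 | intermediate
21 | methyl 2-(dimethoxyphosphoryl)prop-2-enoate | C=C(C(=O)OC)P(=O)(OC)OC | starting material
22 | methyl 2-(dimethoxyphosphoryl)-3-[(1R,5S,7R)-7-(2-hydroxyethyl)-1-[(2R)-1-hydroxypropan-2-yl]-6-azaspiro[4.5]decan-6-yl]propanoate (both epimers at the phosphonate carbon) | C[C@@H](CO)[C@H]1CCC[C@]12CCC[C@H](CCO)N2CC(C(=O)OC)P(=O)(OC)OC | intermediate
23 | methyl 2-(dimethoxyphosphoryl)-3-[(1R,5S,7R)-7-(2-oxoethyl)-1-[(2R)-1-oxopropan-2-yl]-6-azaspiro[4.5]decan-6-yl]propanoate (dialdehyde, not isolated) | C[C@@H](C=O)[C@H]1CCC[C@]12CCC[C@H](CC=O)N2CC(C(=O)OC)P(=O)(OC)OC | intermediate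
24 | tricyclic enoate aldehyde: methyl 2-[(2R)-1-oxopropan-2-yl]spiro[cyclopentane-1,6'-quinolizine]-3'-carboxylate with the C2=C3 double bond, otherwise saturated (5R,9S,13R,14R) | C[C@@H](C=O)[C@H]1CCC[C@]12CCC[C@@H]3CC=C(C(=O)OC)CN23 | intermediate
25 | tricyclic enoate alkyne: as 24 with (2R)-but-3-yn-2-yl in place of the oxopropyl group (5R,9S,13R,14R) | C[C@@H](C#C)[C@H]1CCC[C@]12CCC[C@@H]3CC=C(C(=O)OC)CN23 | intermediate
26 | dihydro-2H-pyran-2,4(3H)-dione | O=C1CC(=O)CCO1 | starting material
27 | 4-chloro-5,6-dihydro-2H-pyran-2-one | O=C1C=C(Cl)CCO1 | intermediate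
28 | hydroxy ynone: 25 acylated at C16 by C17(=O)–CH=C(Cl)–CH2CH2OH, 18E (C17 and C20 cis) | C[C@@H](C#CC(=O)/C=C(/Cl)CCO)[C@H]1CCC[C@]12CCC[C@@H]3CC=C(C(=O)OC)CN23 | intermediate
29 | propargylic alcohol diol: 28 reduced at C17 (17S by CIP with the alkyne present) | C[C@@H](C#C[C@@H](O)/C=C(/Cl)CCO)[C@H]1CCC[C@]12CCC[C@@H]3CC=C(C(=O)OC)CN23 | intermediate
30 | seco acid: carboxylic acid of 29 | C[C@@H](C#C[C@@H](O)/C=C(/Cl)CCO)[C@H]1CCC[C@]12CCC[C@@H]3CC=C(C(=O)O)CN23 | intermediate
31 | mixed anhydride of 30 with 2,4,6-trichlorobenzoic acid (not isolated) | C[C@@H](C#C[C@@H](O)/C=C(/Cl)CCO)[C@H]1CCC[C@]12CCC[C@@H]3CC=C(C(=O)OC(=O)c4c(Cl)cc(Cl)cc4Cl)CN23 | intermediate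
32 | 15,16-didehydro macrolactone (15-membered lactone with C15≡C16; free C17–OH) | C[C@H]1C#C[C@@H](O)/C=C(/Cl)CCOC(=O)C2=CC[C@H]3CCC[C@]4(CCC[C@H]14)N3C2 | intermediate
33 | target macrolactone (5R,9S,13R,14S,17R; 15Z; 18E) | C[C@H]1/C=C\[C@@H](O)/C=C(/Cl)CCOC(=O)C2=CC[C@H]3CCC[C@]4(CCC[C@H]14)N3C2 | target

**Step count and risks**
Total: 19 steps. Longest linear sequence: 17 steps (steps 1–4, 6–13 and 15–19).

Step 7. The cascade may stop after the first C–C bond, because the C5 N,O-acetal can lose ethanol to an enamide, or a second allyl group can be transferred if silane is left over. The fallback sets out from 8 and builds the ring in two separate operations with the N–C5 bond made last. Allylation of 8 with 13 (TiCl4, CH2Cl2, −78 °C) gives (3R,3aR,6aS)-6a-allyl-3-methylhexahydrocyclopenta[b]pyrrol-2(1H)-one F1. Hydrolysis of 10 (aq. CF3CO2H) gives 3-oxopropyl 2,2-dimethylpropanoate F2. Condensation of the lactam N–H of F1 with F2 under TiCl4 generates the exocyclic N-acyliminium ion and closes the piperidine ring by the aza-Prins mode, which comes back to the route at 15.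

Step 9. Hydride reduction of the lactam may follow the C–O cleavage course and give the tricyclic tertiary amine, or stop at the hemiaminal. The fallback sets out from 16. O-Methylation with Me3OBF4 (CH2Cl2) gives the O-methyl iminium ether tetrafluoroborate F3. Mild basic hydrolysis (aq. NaHCO3) cleaves its C–N bond to the amino ester methyl (2R)-2-[(1R,5S)-7-[2-(pivaloyloxy)ethyl]-6-azaspiro[4.5]decan-1-yl]propanoate F4. Reduction of both ester groups with LiAlH4 comes back to the route at 17.

Step 15. The acetylide may add in a conjugate addition–elimination sense at the chlorine-bearing carbon of 27, or the amide base may deprotonate the enoate of 25. The fallback sets out from 27. Reduction with i-Bu2AlH (CH2Cl2, −78 °C) gives the lactol 4-chloro-5,6-dihydro-2H-pyran-2-ol F5. Its open hydroxy-aldehyde form takes up the zinc acetylide of 25 (Me2Zn, ProPhenol ligand chosen for the target C17 configuration) in a catalyst-controlled alkynylation. This by-passes 28 and step 16 and comes back to the route at 29.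

Further compounds
F1 | step 7 | (3R,3aR,6aS)-6a-allyl-3-methylhexahydrocyclopenta[b]pyrrol-2(1H)-one | C[C@@H]1[C@H]2CCC[C@@]2(CC=C)NC1=O
F2 | step 7 | 3-oxopropyl 2,2-dimethylpropanoate | CC(C)(C)C(=O)OCCC=O
F3 | step 9 | O-methyl iminium ether tetrafluoroborate of 16 | C[C@@H]1[C@H]2CCC[C@]23CCCC(CCOC(=O)C(C)(C)C)[N+]3=C1OC.F[B-](F)(F)F
F4 | step 9 | methyl (2R)-2-[(1R,5S)-7-[2-(pivaloyloxy)ethyl]-6-azaspiro[4.5]decan-1-yl]propanoate | C[C@@H](C(=O)OC)[C@H]1CCC[C@]12CCCC(CCOC(=O)C(C)(C)C)N2
F5 | step 15 | 4-chloro-5,6-dihydro-2H-pyran-2-ol | OC1C=C(Cl)CCO1
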